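If a molecule of J behaves the same whatever [J] it started in, the percent of G in a flask depends on its time and not on its charge. Two runs support this: their [J] differed 6.54-fold, yet at 15.0 min G stood at 28.7 % and 28.9 %.

| setting | Tuesday's | Thursday's | green | teal |
|---|---|---|---|---|
| J | 0.26 M | 1.7 M | 2.0 M | 0.47 M |
| remark | run made earlier | run made earlier |  |  |
| time |  |  | 12 min | 20 min |

- Tuesday's (time / min: G / %, J / %): 0.833: 2.1, 83.3; 2.00: 5.1, 63.0; 4.00: 8.2, 39.2; 6.00: 11.2, 26.4; 8.00: 17.6, 18.8; 12.0: 24.5, 8.7; 15.0: 28.7, 5.9
- Thursday's (time / min: G / %, J / %): 1.00: 2.1, 80.4; 1.50: 1.3, 68.3; 2.50: 6.1, 53.9; 4.00: 9.5, 39.9; 6.00: 12.0, 24.9; 10.0: 19.7, 12.9; 15.0: 28.9, 7.4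

(each reading ± 1 percentage point)

* the flask that ends with the higher amount of G, in percent of the J charged, or "neither" when 2 percentage points or less lies between them (green / teal / neither)
* final G, as a percentage of the J charged, in green
* final G, as a percentage of the J charged, in teal



Follow one molecule through Tuesday's run. By 15.0 min, the readings put its chance of still being J at 5.9 %, of being G at 28.7 %, and of being in some unseen form at 65.4 %. So it is unseen more often than it is G.

G climbs nearly in step with time. We therefore define the hand-over time T, the whole charge divided by the pace at which G appeared up to the last reading of each run: 52.1 min. It is a measure of pace, not a time at which any flask is full of G. Time over T is one number, our straight-line estimate of the yield. Green gets 23.0 % and teal gets 38.4 %, so by this estimate teal ends higher, by 15 percentage points, which is beyond the margin of 2 points.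

Is one number enough? For Thursday's reading at 10.0 min, time over T gives 19.2 % against 19.7 % read, a gap within the scatter of 1 point. But teal's 20 min lies past the last reading at 15.0 min, so its number is the weaker one.

The forecast says teal, with green at 24.8 % (22.5 % to 27 %) and teal at 37.5 % (34 % to 41 %), and it warns: “Teal at 20 min is an extrapolation”.

The simulation gives green 24.1 % and teal 33.0 %, so teal does end higher.

    G ⇌ E (K = 1.30, k = 9.42 × 10⁻⁴ s⁻¹)
    E ⇌ J (k = 2.49 × 10⁻⁴ s⁻¹)
    J ⇌ G (K = 11.8, k = 2.16 × 10⁻⁴ s⁻¹)
    G → X (k = 4.36 × 10⁻⁵ s⁻¹)

Our line stays close for green, but for teal it overshoots by 5.4 points. Inside the readings, the same reckoning serves for green stopped at 3.0 min. Time over T gives 5.76 %, and that flask holds 5.69 % as G, with 49.3 % still J and 45.0 % as E.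

The earlier runs and the new flask were computed with constants of no real substance; the scatter is artificial.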